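## Plan

1. Retrosynthetic cuts, in order: the C8–CH2 bond of the prenyl group (back to a prenyl ether on O5); the C4–C4a bond of the pyran together with its O1–C2 closure (back to an aryl 1,1-dimethylpropargyl ether); the O–CMe2 bond of that ether; the CH2–aryl bond of a deoxybenzoin whose CH2 becomes the second carbonyl.
2. Forward: the ring-A acetophenone is α-arylated with the ring-B aryl bromide and oxidised to the benzil. The non-chelated hydroxyl is propargylated, heating closes the pyran (the only ring made), and the prenyl group is then moved from O5 to C8.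
3. Enabling feature: C4a lies between the C5 hydroxyl, which is hydrogen-bonded to the C6 ketone, and the C8a oxygen. That oxygen can carry O1–C2(Me2)–C3–C4 as a propargyl ether, and the chelate steers the sigmatropic shift to C4a.
4. Protecting groups: MOM on the two ring-A hydroxyls, because an acetal cannot migrate to the enolate oxygen; it is removed by acid after the oxidation. TIPS on the ring-B phenol, kept to the last step and removed by fluoride.
5. Stereochemistry: the target has no stereocentre and its C3=C4 bond is cis by ring constraint, so nothing has to be set.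

Key step: step 7

Assumption: because the target is achiral, "single enantiomer" imposes no stereochemical task. Atom labels C2–C8a are the chromene numbering of the target; in open-chain precursors the ring-A carbons are counted from the acyl-bearing carbon.

## Route

Step 1
Reactants: 1 2',4'-dihydroxy-6'-methoxyacetophenone
Product: 2 1-[2-methoxy-4,6-bis(methoxymethoxy)phenyl]ethan-1-one
Conditions: NaH (2.3 equiv), MOMCl (2.5 equiv), DMF, 0 °C → rt
Reagents that add atoms: chloromethyl methyl ether (MOMCl), COCCl
Why: Williamson-type O-alkylation in which NaH converts both phenols, including the hydrogen-bonded one, into phenoxides that displace chloride from MOMCl, so that no acidic O–H interferes with the enolate chemistry that follows.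

Step 2
Reactants: 3 4-bromophenol
Product: 4 (4-bromophenoxy)triisopropylsilane
Conditions: TIPSCl, imidazole, DMF, rt
Reagents that add atoms: triisopropylsilyl chloride (TIPSCl), CC(C)[Si](Cl)(C(C)C)C(C)C
Why: Imidazole-mediated O-silylation of a phenol, giving a hindered aryl silyl ether that is expected to withstand alkoxide, aqueous acid and heat and to leave only with fluoride.

Step 3
Reactants: 2 1-[2-methoxy-4,6-bis(methoxymethoxy)phenyl]ethan-1-one; 4 (4-bromophenoxy)triisopropylsilane
Product: 5 1-[2-methoxy-4,6-bis(methoxymethoxy)phenyl]-2-[4-(triisopropylsilyloxy)phenyl]ethan-1-one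
Conditions: Pd2(dba)3 (2 mol %), Xantphos (5 mol %), NaOtBu (2.2 equiv), toluene, 80 °C, slight excess of 2
Reagents that add atoms: none
Why: Palladium-catalysed α-arylation of a methyl ketone enolate (Buchwald–Hartwig type), in which oxidative addition of the aryl bromide, enolate binding and reductive elimination from the wide-bite-angle Xantphos complex should stop at monoarylation, while the acetal groups on ring A offer the enolate nothing that can migrate.

Step 4
Reactants: 5 1-[2-methoxy-4,6-bis(methoxymethoxy)phenyl]-2-[4-(triisopropylsilyloxy)phenyl]ethan-1-one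
Product: 6 1-[2-methoxy-4,6-bis(methoxymethoxy)phenyl]-2-[4-(triisopropylsilyloxy)phenyl]ethane-1,2-dione
Conditions: SeO2 (1.5 equiv), 1,4-dioxane, 100 °C
Reagents that add atoms: selenium dioxide, O=[Se]=O
Why: Riley oxidation, the standard conversion of a deoxybenzoin into a benzil, acting on a CH2 that enolises easily between the ketone and the aryl ring while every phenol is still masked against the oxidant.

Step 5
Reactants: 6 1-[2-methoxy-4,6-bis(methoxymethoxy)phenyl]-2-[4-(triisopropylsilyloxy)phenyl]ethane-1,2-dione
Product: 7 1-(2,4-dihydroxy-6-methoxyphenyl)-2-[4-(triisopropylsilyloxy)phenyl]ethane-1,2-dione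
Conditions: 3 M aq. HCl, MeOH, 50 °C
Reagents that add atoms: none
Why: Acid-catalysed acetal exchange with methanol removes both MOM groups and traps the formaldehyde unit as its dimethyl acetal, whereas the aryl TIPS ether, which acid cleaves only very slowly, and the diketone should persist.

Step 6
Reactants: 7 1-(2,4-dihydroxy-6-methoxyphenyl)-2-[4-(triisopropylsilyloxy)phenyl]ethane-1,2-dione; 8 3-chloro-3-methylbut-1-yne
Product: 9 1-[2-hydroxy-6-methoxy-4-(2-methylbut-3-yn-2-yloxy)phenyl]-2-[4-(triisopropylsilyloxy)phenyl]ethane-1,2-dione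
Conditions: DBU (1.2 equiv), CuCl2·2H2O (1 mol %), MeCN, 0 °C, N2
Reagents that add atoms: none
Why: Copper-catalysed propargylic etherification of a tertiary propargylic chloride through a copper acetylide, in which the more acidic, non-hydrogen-bonded 4-phenoxide reacts and the chelated 2-hydroxyl stays free; acetonitrile replaces acetone, which could add to the diketone under base.

Step 7
Reactants: 9 1-[2-hydroxy-6-methoxy-4-(2-methylbut-3-yn-2-yloxy)phenyl]-2-[4-(triisopropylsilyloxy)phenyl]ethane-1,2-dione
Product: 13 1-(5-hydroxy-7-methoxy-2,2-dimethyl-2H-chromen-6-yl)-2-[4-(triisopropylsilyloxy)phenyl]ethane-1,2-dione, via allenyl dienone 10 (not isolated), via allenyl phenol 11 (not isolated), via o-quinone methide 12 (not isolated)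
Conditions: degassed o-xylene, 140 °C
Reagents that add atoms: none
Why: Heating sets off an aromatic propargyl Claisen [3,3] shift that bonds the alkyne terminus to the ring carbon between the two oxygens (the C4–C4a bond) and gives allenyl dienone 10, which enolises to allenyl phenol 11. A 1,5-hydrogen shift from the hydroxyl just released to the central allene carbon then gives the cis-configured o-quinone methide 12, and a thermal disrotatory oxa-6π electrocyclisation forms the O1–C2 bond and so closes the six-membered pyran ring. The closest known reaction type is the thermal rearrangement of aryl 1,1-dimethylpropargyl ethers to 2,2-dimethyl-2H-chromenes, which is established for 2-hydroxyaryl ketones. No stereocentre arises. The step needs regioselectivity between the two free ortho carbons: the hydroxyl hydrogen-bonded to the adjacent ketone fixes the bond alternation of the arene so that the ring bond towards the carbon flanked by two oxygens has the higher double-bond character, and a non-polar, non-basic solvent keeps that chelate closed. The same hydrogen bond holds the C5 hydroxyl proton back from the hydrogen shift, so closure should use the former ether oxygen and keep the chelated 5-hydroxy-6-acyl pattern.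

Step 8
Reactants: 13 1-(5-hydroxy-7-methoxy-2,2-dimethyl-2H-chromen-6-yl)-2-[4-(triisopropylsilyloxy)phenyl]ethane-1,2-dione; 14 1-bromo-3-methylbut-2-ene (prenyl bromide)
Product: 15 1-[7-methoxy-2,2-dimethyl-5-(3-methylbut-2-en-1-yloxy)-2H-chromen-6-yl]-2-[4-(triisopropylsilyloxy)phenyl]ethane-1,2-dione
Conditions: K2CO3 (3 equiv), MeCN, 60 °C
Reagents that add atoms: none
Why: Williamson etherification in which carbonate deprotonates the chelated C5 hydroxyl, the only free O–H, and the phenoxide displaces bromide from the primary allylic bromide by SN2; a non-enolisable solvent again protects the diketone.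

Step 9
Reactants: 15 1-[7-methoxy-2,2-dimethyl-5-(3-methylbut-2-en-1-yloxy)-2H-chromen-6-yl]-2-[4-(triisopropylsilyloxy)phenyl]ethane-1,2-dione
Product: 18 1-[5-hydroxy-7-methoxy-2,2-dimethyl-8-(3-methylbut-2-en-1-yl)-2H-chromen-6-yl]-2-[4-(triisopropylsilyloxy)phenyl]ethane-1,2-dione, via ortho-dienone 16 (not isolated), via para-dienone 17 (not isolated)
Conditions: degassed PhNEt2, 190 °C, sealed tube
Reagents that add atoms: none
Why: Aromatic para-Claisen rearrangement (Claisen–Cope sequence): both carbons ortho to the ether oxygen are substituted, so the first [3,3] shift gives a dienone that cannot enolise (drawn with the 1,1-dimethylallyl group on C6; whichever blocked ortho carbon receives it, the outcome is the same), the second [3,3] shift delivers the group, re-inverted to a normal prenyl, to C8 as the only unsubstituted ring carbon, and enolisation of 17 restores the chelated phenol, while the amine solvent buffers traces of acid that would ionise the prenyl ether.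

Step 10
Reactants: 18 1-[5-hydroxy-7-methoxy-2,2-dimethyl-8-(3-methylbut-2-en-1-yl)-2H-chromen-6-yl]-2-[4-(triisopropylsilyloxy)phenyl]ethane-1,2-dione
Product: 19 1-[5-hydroxy-7-methoxy-2,2-dimethyl-8-(3-methylbut-2-en-1-yl)-2H-chromen-6-yl]-2-(4-hydroxyphenyl)ethane-1,2-dione (CNP0184805.0)
Conditions: TBAF (1.1 equiv), AcOH (1.2 equiv), THF, 0 °C
Reagents that add atoms: none
Why: Fluoride-induced Si–O cleavage (silyl ether deprotection) driven by the strong Si–F bond, buffered with acetic acid so that the diketone, the chromene and the prenyl group are left alone; the target is achiral, so no stereocentre is at stake.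

## Compound list

1 | 2',4'-dihydroxy-6'-methoxyacetophenone | CC(=O)c1c(O)cc(O)cc1OC | starting material
2 | 1-[2-methoxy-4,6-bis(methoxymethoxy)phenyl]ethan-1-one | CC(=O)c1c(OCOC)cc(OCOC)cc1OC | intermediate
3 | 4-bromophenol | Oc1ccc(Br)cc1 | starting material
4 | (4-bromophenoxy)triisopropylsilane | CC(C)[Si](Oc1ccc(Br)cc1)(C(C)C)C(C)C | intermediate
5 | 1-[2-methoxy-4,6-bis(methoxymethoxy)phenyl]-2-[4-(triisopropylsilyloxy)phenyl]ethan-1-one | COc1cc(OCOC)cc(OCOC)c1C(=O)Cc2ccc(O[Si](C(C)C)(C(C)C)C(C)C)cc2 | intermediate
6 | 1-[2-methoxy-4,6-bis(methoxymethoxy)phenyl]-2-[4-(triisopropylsilyloxy)phenyl]ethane-1,2-dione | COc1cc(OCOC)cc(OCOC)c1C(=O)C(=O)c2ccc(O[Si](C(C)C)(C(C)C)C(C)C)cc2 | intermediate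
7 | 1-(2,4-dihydroxy-6-methoxyphenyl)-2-[4-(triisopropylsilyloxy)phenyl]ethane-1,2-dione | COc1cc(O)cc(O)c1C(=O)C(=O)c2ccc(O[Si](C(C)C)(C(C)C)C(C)C)cc2 | intermediate
8 | 3-chloro-3-methylbut-1-yne | CC(C)(Cl)C#C | starting material
9 | 1-[2-hydroxy-6-methoxy-4-(2-methylbut-3-yn-2-yloxy)phenyl]-2-[4-(triisopropylsilyloxy)phenyl]ethane-1,2-dione | COc1cc(OC(C)(C)C#C)cc(O)c1C(=O)C(=O)c2ccc(O[Si](C(C)C)(C(C)C)C(C)C)cc2 | intermediate
10 | allenyl dienone: 1-[2-hydroxy-6-methoxy-3-(3-methylbuta-1,2-dien-1-yl)-4-oxocyclohexa-1,5-dien-1-yl]-2-[4-(triisopropylsilyloxy)phenyl]ethane-1,2-dione (racemic at the sp3 ring carbon; not isolated) | COC1=CC(=O)C(C=C=C(C)C)C(O)=C1C(=O)C(=O)c2ccc(O[Si](C(C)C)(C(C)C)C(C)C)cc2 | intermediate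
11 | allenyl phenol: 1-[2,4-dihydroxy-6-methoxy-3-(3-methylbuta-1,2-dien-1-yl)phenyl]-2-[4-(triisopropylsilyloxy)phenyl]ethane-1,2-dione (not isolated) | COc1cc(O)c(C=C=C(C)C)c(O)c1C(=O)C(=O)c2ccc(O[Si](C(C)C)(C(C)C)C(C)C)cc2 | intermediate
12 | o-quinone methide: 1-[2-hydroxy-6-methoxy-3-(3-methylbut-2-en-1-ylidene)-4-oxocyclohexa-1,5-dien-1-yl]-2-[4-(triisopropylsilyloxy)phenyl]ethane-1,2-dione, butenylidene chain cis to the ring carbonyl (not isolated) | COC1=CC(=O)/C(=C\C=C(C)C)C(O)=C1C(=O)C(=O)c2ccc(O[Si](C(C)C)(C(C)C)C(C)C)cc2 | intermediate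
13 | 1-(5-hydroxy-7-methoxy-2,2-dimethyl-2H-chromen-6-yl)-2-[4-(triisopropylsilyloxy)phenyl]ethane-1,2-dione | COc1cc2OC(C)(C)C=Cc2c(O)c1C(=O)C(=O)c3ccc(O[Si](C(C)C)(C(C)C)C(C)C)cc3 | intermediate
14 | 1-bromo-3-methylbut-2-ene (prenyl bromide) | CC(C)=CCBr | starting material
15 | 1-[7-methoxy-2,2-dimethyl-5-(3-methylbut-2-en-1-yloxy)-2H-chromen-6-yl]-2-[4-(triisopropylsilyloxy)phenyl]ethane-1,2-dione | COc1cc2OC(C)(C)C=Cc2c(OCC=C(C)C)c1C(=O)C(=O)c3ccc(O[Si](C(C)C)(C(C)C)C(C)C)cc3 | intermediate
16 | ortho-dienone: 1-[7-methoxy-2,2-dimethyl-6-(2-methylbut-3-en-2-yl)-5-oxo-5,6-dihydro-2H-chromen-6-yl]-2-[4-(triisopropylsilyloxy)phenyl]ethane-1,2-dione (racemic; not isolated) | COC1=CC2=C(C=CC(C)(C)O2)C(=O)C1(C(=O)C(=O)c3ccc(O[Si](C(C)C)(C(C)C)C(C)C)cc3)C(C)(C)C=C | intermediate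
17 | para-dienone: 1-[7-methoxy-2,2-dimethyl-8-(3-methylbut-2-en-1-yl)-5-oxo-5,8-dihydro-2H-chromen-6-yl]-2-[4-(triisopropylsilyloxy)phenyl]ethane-1,2-dione (racemic; not isolated) | COC1=C(C(=O)C(=O)c3ccc(O[Si](C(C)C)(C(C)C)C(C)C)cc3)C(=O)C2=C(OC(C)(C)C=C2)C1CC=C(C)C | intermediate
18 | 1-[5-hydroxy-7-methoxy-2,2-dimethyl-8-(3-methylbut-2-en-1-yl)-2H-chromen-6-yl]-2-[4-(triisopropylsilyloxy)phenyl]ethane-1,2-dione | COc1c(CC=C(C)C)c2OC(C)(C)C=Cc2c(O)c1C(=O)C(=O)c3ccc(O[Si](C(C)C)(C(C)C)C(C)C)cc3 | intermediate
19 | 1-[5-hydroxy-7-methoxy-2,2-dimethyl-8-(3-methylbut-2-en-1-yl)-2H-chromen-6-yl]-2-(4-hydroxyphenyl)ethane-1,2-dione (CNP0184805.0, achiral) | COc1c(CC=C(C)C)c2c(c(O)c1C(=O)C(=O)c1ccc(O)cc1)C=CC(C)(C)O2 | target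

## Step count and risks

Total steps: 10. Longest linear sequence: 9 steps (steps 1 and 3–10, from 1 to 19); step 2 is a one-step side branch.

Steps most likely to fail, riskiest first:

**Step 9.** At 190 °C the prenyl ether may ionise and lose the prenyl group, the blocked ortho-dienone may leak into other sigmatropic or acyl-shift channels, and the diketone may degrade on prolonged heating. The fallback makes the C8–C bond by cross-coupling and sets out from 13. Electrophilic iodination at C8, the only free and strongly activated arene position (NIS, MeCN, 0 °C), should give 1-(5-hydroxy-8-iodo-7-methoxy-2,2-dimethyl-2H-chromen-6-yl)-2-[4-(triisopropylsilyloxy)phenyl]ethane-1,2-dione F1. Stille coupling of F1 with tributyl(3-methylbut-2-en-1-yl)stannane (Pd(PPh3)4, DMF, 90 °C) should then give 18, where the route is rejoined; steps 8 and 9 are not needed.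

**Step 7.** If the hydrogen bond is loosened, part of the shift may go to the ortho carbon next to the methoxy group, and the cascade may stall before ring closure. The fallback replaces the sigmatropic C–C bond formation by an electrophilic substitution and sets out from 7. Condensation with 3-methylbut-2-enal under ethylenediammonium diacetate catalysis in refluxing xylene should engage the most nucleophilic ring carbon, the one flanked by two hydroxyls, and after loss of water pass through the same o-quinone methide 12 to 13, where the route is rejoined. No compound outside the list is formed, and step 6 is not needed.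

**Step 3.** The twisted, doubly ortho-substituted ketone may arylate slowly, a second arylation or aldol self-condensation may compete, and alkoxide may erode the silyl ether. The fallback joins the two rings by carbonyl addition and sets out from 2. Riley oxidation of the methyl ketone (SeO2, dioxane–water, 90 °C) should give 2-[2-methoxy-4,6-bis(methoxymethoxy)phenyl]-2-oxoacetaldehyde F2. Bromide 4 is converted with magnesium in THF into bromo[4-(triisopropylsilyloxy)phenyl]magnesium F3, which should add at −78 °C to the aldehyde of F2, the ketone being shielded by its two ortho substituents. This gives racemic 2-hydroxy-1-[2-methoxy-4,6-bis(methoxymethoxy)phenyl]-2-[4-(triisopropylsilyloxy)phenyl]ethan-1-one F4, whose stereocentre is erased on oxidation (MnO2, CH2Cl2) to 6, where the route is rejoined; steps 3 and 4 are replaced.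

## Further compounds

F1 | step 9 | 1-(5-hydroxy-8-iodo-7-methoxy-2,2-dimethyl-2H-chromen-6-yl)-2-[4-(triisopropylsilyloxy)phenyl]ethane-1,2-dione | COc1c(I)c2OC(C)(C)C=Cc2c(O)c1C(=O)C(=O)c3ccc(O[Si](C(C)C)(C(C)C)C(C)C)cc3
F0 | step 7 | none | none
F2 | step 3 | 2-[2-methoxy-4,6-bis(methoxymethoxy)phenyl]-2-oxoacetaldehyde | COc1cc(OCOC)cc(OCOC)c1C(=O)C=O
F3 | step 3 | bromo[4-(triisopropylsilyloxy)phenyl]magnesium | CC(C)[Si](Oc1ccc([Mg]Br)cc1)(C(C)C)C(C)C
F4 | step 3 | 2-hydroxy-1-[2-methoxy-4,6-bis(methoxymethoxy)phenyl]-2-[4-(triisopropylsilyloxy)phenyl]ethan-1-one (racemic) | COc1cc(OCOC)cc(OCOC)c1C(=O)C(O)c2ccc(O[Si](C(C)C)(C(C)C)C(C)C)cc2
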